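**Plan**
Retrosynthesis: the O-benzyl and O-methyl bonds are undone first, then the single biaryl bond between C5' of the flavanone ring B and C6 of the flavone ring A is cut; no ring of either flavonoid is opened.
Forward: (S)-hesperetin 1 already holds rings A, B and C of the flavanone; its 7-OH is benzylated (2) and the product is joined to apigenin 3, which brings the complete flavone.
Enabling feature: ring B of 1 is a guaiacol (3'-OH, 4'-OMe). Oxidation gives the masked ortho-benzoquinone 4 (C3' carbonyl, C4' dimethyl ketal), in which C5', the carbon next to the ketal, is the δ-carbon of a 2,4-dienone. C6 of 3, flanked by O5 and O7, is a phloroglucinol-type carbon nucleophile.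
Dearomatisation of ring B thus inverts its polarity; 1,6-addition of C6 and loss of methanol rebuild the arene as biaryl 5, and BBr3 then unmasks the target 6.
Stereochemistry: the only stereocentre, C2 (S), comes from 1 and is never made or broken.

Key step: step 2

Assumption: (S)-hesperetin of high enantiomeric purity is taken as commercial, and the biaryl axis (three small oxygen ortho substituents and one hydrogen) is treated as freely rotating, as in the structure given.

**Step 1**
Reactants: 1 (S)-hesperetin
Product: 2 (2S)-7-(benzyloxy)-5-hydroxy-2-(3-hydroxy-4-methoxyphenyl)-2,3-dihydro-4H-chromen-4-one (7-O-benzylhesperetin)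
Conditions: BnBr (1.05 equiv), KHCO3 (1.5 equiv), DMF, 40 °C
Reagents that add atoms: benzyl bromide, BrCc1ccccc1
Why: Williamson ether synthesis on the most acidic phenol: the 7-OH is para to the C4 carbonyl and is the only hydroxyl that KHCO3 ionises, whereas the 5-OH is locked in a hydrogen bond to the carbonyl and the 3'-OH is an ordinary guaiacol hydroxyl, and the weak base should leave the C2 centre alone.

**Step 2**
Reactants: 2 7-O-benzylhesperetin; 3 apigenin
Product: 5 (2S)-7-(benzyloxy)-2-{3-[5,7-dihydroxy-2-(4-hydroxyphenyl)-4-oxo-4H-chromen-6-yl]-5-hydroxy-4-methoxyphenyl}-5-hydroxy-2,3-dihydro-4H-chromen-4-one, via masked ortho-benzoquinone 4 (not isolated)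
Conditions: PhI(OAc)2 (1.0 equiv), MeOH, −10 °C; then 3 (2 equiv), Et3N (5 equiv), DMF, −10 → 20 °C; then AcOH
Reagents that add atoms: methanol, CO (supplies one of the two equivalent ketal methoxy groups of 4, either of which may be the one kept in 5)
Why: Proposed new method: PhI(OAc)2 in MeOH dearomatises the guaiacol ring B of 2 to the masked ortho-benzoquinone 4, a linear 2,4-dienone (O=C3'–C2'=C1'–C6'=C5') whose δ-carbon C5' sits next to the ketal carbon C4'; the 7-oxide of 3 attacks C5' through its C6 in a vinylogous (1,6) Michael addition, ring A of the flavone re-aromatises by tautomerisation, and E1cB loss of methanol from C4' re-aromatises ring B, so that the guaiacol has reacted with inverted polarity at the carbon ortho to its methoxy group. The closest known reaction types are the Michael addition–aromatisation of electron-rich arenes to masked ortho-benzoquinones made in situ from 2-methoxyphenols, and the conjugate addition–elimination of carbon nucleophiles on para-quinone monoketals; new here are the 1,6 course on a dienone with a carbon substituent on its β-carbon and a free hydroxyflavone anion as the arene. No ring is closed and no stereocentre is made: C5' is sp3 only in passing and the biaryl axis is not a stable stereo-element. Site selectivity on ring B is secured by the substrate, because C4' is a ketal and not a carbonyl, which shuts off the 1,4 mode that leads an ortho-quinone to C6', and because the β-carbon C1' is fully substituted, so that addition there is reversible and cannot end in an arene. On the flavone the carbon nucleophile is the ring A position between O5 and O7 (C6), C-attack being favoured over reversible O-attack in the protic medium, while C8 is the competing site. Chemoselectivity rests on charge, since Et3N ionises only the 7-OH of 3, whereas ring A of 4 is capped at O7 and keeps a chelated, un-ionised 5-OH, and the mild base at or below 20 °C leaves C2 untouched.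

**Step 3**
Reactants: 5 biaryl benzyl methyl ether
Product: 6 (2S)-2-{3-[5,7-dihydroxy-2-(4-hydroxyphenyl)-4-oxo-4H-chromen-6-yl]-4,5-dihydroxyphenyl}-5,7-dihydroxy-2,3-dihydro-4H-chromen-4-one (target)
Conditions: BBr3 (10 equiv), C6HMe5 (3 equiv), CH2Cl2, −78 → 0 °C; then H2O
Reagents that add atoms: none
Why: Boron tribromide ether cleavage: the benzyl ether ionises at low temperature with the benzyl cation trapped by pentamethylbenzene, the C4' methyl ether is cleaved by bromide attack on the methyl group of the boron-bound oxygen next to the O3'–boron bond, and the flavanone ring oxygen, a poor donor because it is a vinylogous ester oxygen, should not ionise the C2–O bond, so the (S) centre should be retained.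

**Compound list**
1 | (S)-hesperetin, (2S)-5,7-dihydroxy-2-(3-hydroxy-4-methoxyphenyl)-2,3-dihydro-4H-chromen-4-one | O=C1C[C@@H](c2ccc(OC)c(O)c2)Oc2cc(O)cc(O)c21 | starting material
2 | (2S)-7-(benzyloxy)-5-hydroxy-2-(3-hydroxy-4-methoxyphenyl)-2,3-dihydro-4H-chromen-4-one | O=C1C[C@@H](c2ccc(OC)c(O)c2)Oc2cc(OCc3ccccc3)cc(O)c21 | intermediate
3 | apigenin, 5,7-dihydroxy-2-(4-hydroxyphenyl)-4H-chromen-4-one | O=c1cc(-c2ccc(O)cc2)oc2cc(O)cc(O)c12 | starting material
4 | (2S)-7-(benzyloxy)-2-(4,4-dimethoxy-3-oxocyclohexa-1,5-dien-1-yl)-5-hydroxy-2,3-dihydro-4H-chromen-4-one (masked ortho-benzoquinone) | O=C1C[C@@H](C2=CC(=O)C(OC)(OC)C=C2)Oc2cc(OCc3ccccc3)cc(O)c21 | intermediate (not isolated)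
5 | (2S)-7-(benzyloxy)-2-{3-[5,7-dihydroxy-2-(4-hydroxyphenyl)-4-oxo-4H-chromen-6-yl]-5-hydroxy-4-methoxyphenyl}-5-hydroxy-2,3-dihydro-4H-chromen-4-one | O=C1C[C@@H](c2cc(O)c(OC)c(-c3c(O)cc4oc(-c5ccc(O)cc5)cc(=O)c4c3O)c2)Oc2cc(OCc3ccccc3)cc(O)c21 | intermediate
6 | (2S)-2-{3-[5,7-dihydroxy-2-(4-hydroxyphenyl)-4-oxo-4H-chromen-6-yl]-4,5-dihydroxyphenyl}-5,7-dihydroxy-2,3-dihydro-4H-chromen-4-one | O=C1C[C@@H](c2cc(O)c(O)c(-c3c(O)cc4oc(-c5ccc(O)cc5)cc(=O)c4c3O)c2)Oc2cc(O)cc(O)c21 | target

Total step count: 3
Longest linear sequence: 3 steps (1 → 2 → 5 → 6)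

**Steps most likely to fail**

Step 2 (labelled step). What may go wrong:
- poor site selectivity on the flavone, with attack through C8 instead of C6;
- ionisation of the ketal, which would steer the arene to C6' of ring B;
- Diels–Alder dimerisation of the dienone before it is trapped;
- O-arylation in place of C-arylation.

The fallback uses known chemistry and fixes the position on both partners before they are joined; it sets out from 1 and 3 and comes back to the route at 6. From 1, sterically controlled C–H borylation (HBpin, 3 equiv, to mask the three hydroxyls in the flask as O–Bpin, then B2pin2, [Ir(OMe)(cod)]2, 4,4'-di-tert-butyl-2,2'-bipyridine, THF, 80 °C; methanolic work-up) should put boron on the ring B C–H that has only one ortho substituent, and that the small methoxy group, giving the 5'-pinacolboronate of hesperetin F1. From 3, BnBr and K2CO3 in DMF should give 7,4'-di-O-benzylapigenin F2, and its free, chelated 5-OH directs iodination with benzyltrimethylammonium dichloroiodate and CaCO3 in CH2Cl2–MeOH to C6, giving the 6-iodoflavone F3. Suzuki–Miyaura coupling of F1 with F3 (Pd(OAc)2, SPhos, K3PO4, THF–H2O, 40 °C) should give the biaryl dibenzyl methyl ether F4, and the conditions of step 3 then cleave its two benzyl ethers and its methyl ether to give 6.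

Step 3. What may go wrong: loss of configurational integrity at C2 through Lewis acid-induced opening and re-closure of the pyranone ring, incomplete cleavage of the hindered methyl ether, or C-benzylation of the electron-rich rings. The fallback replaces Lewis acid cleavage by oxidative demethylation followed by hydrogenolysis; it sets out from 5 and comes back at 6. 2-Iodoxybenzoic acid in DMF at 0 °C should oxidise only the electron-rich guaiacol ring (the other phenols are chelated or sit on acyl-deactivated rings), with loss of methanol, to the ortho-quinone F5. This is reduced in the same flask with aqueous Na2S2O4 to the catechol 7-O-benzyl ether F6, and hydrogenolysis (H2, Pd/C, EtOAc–MeOH, 20 °C) then removes the benzyl group to give 6.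

Step 1. What may go wrong: alkylation at O3' as well, or base-induced opening of the pyranone ring that would erode C2. The fallback is a Mitsunobu etherification under neutral conditions; it sets out from 1 and comes back at 2. BnOH, PPh3 and diisopropyl azodicarboxylate in THF at 0 → 20 °C engage only the most acidic phenol (7-OH) and give 2 directly, with no further compound F0.

**Further compounds**
F1 | step 2 | (2S)-5,7-dihydroxy-2-[3-hydroxy-4-methoxy-5-(4,4,5,5-tetramethyl-1,3,2-dioxaborolan-2-yl)phenyl]-2,3-dihydro-4H-chromen-4-one | O=C1C[C@@H](c2cc(O)c(OC)c(B3OC(C)(C)C(C)(C)O3)c2)Oc2cc(O)cc(O)c21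
F2 | step 2 | 7-(benzyloxy)-2-[4-(benzyloxy)phenyl]-5-hydroxy-4H-chromen-4-one | O=c1cc(-c2ccc(OCc3ccccc3)cc2)oc2cc(OCc3ccccc3)cc(O)c12
F3 | step 2 | 7-(benzyloxy)-2-[4-(benzyloxy)phenyl]-5-hydroxy-6-iodo-4H-chromen-4-one | O=c1cc(-c2ccc(OCc3ccccc3)cc2)oc2cc(OCc3ccccc3)c(I)c(O)c12
F4 | step 2 | (2S)-2-(3-{7-(benzyloxy)-2-[4-(benzyloxy)phenyl]-5-hydroxy-4-oxo-4H-chromen-6-yl}-5-hydroxy-4-methoxyphenyl)-5,7-dihydroxy-2,3-dihydro-4H-chromen-4-one | O=C1C[C@@H](c2cc(O)c(OC)c(-c3c(OCc4ccccc4)cc4oc(-c5ccc(OCc6ccccc6)cc5)cc(=O)c4c3O)c2)Oc2cc(O)cc(O)c21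
F5 | step 3 | (2S)-7-(benzyloxy)-2-{5-[5,7-dihydroxy-2-(4-hydroxyphenyl)-4-oxo-4H-chromen-6-yl]-3,4-dioxocyclohexa-1,5-dien-1-yl}-5-hydroxy-2,3-dihydro-4H-chromen-4-one | O=C1C[C@@H](C2=CC(=O)C(=O)C(-c3c(O)cc4oc(-c5ccc(O)cc5)cc(=O)c4c3O)=C2)Oc2cc(OCc3ccccc3)cc(O)c21
F6 | step 3 | (2S)-7-(benzyloxy)-2-{3-[5,7-dihydroxy-2-(4-hydroxyphenyl)-4-oxo-4H-chromen-6-yl]-4,5-dihydroxyphenyl}-5-hydroxy-2,3-dihydro-4H-chromen-4-one | O=C1C[C@@H](c2cc(O)c(O)c(-c3c(O)cc4oc(-c5ccc(O)cc5)cc(=O)c4c3O)c2)Oc2cc(OCc3ccccc3)cc(O)c21
F0 | step 1 | none | none
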